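**Target:** (2S)-2-heptadecyl-5,7-dihydroxy-6,8-dimethylchroman-4-one (9), C28H46O4. One stereocentre, C2 (priorities O1 > C3 > chain carbon > H, which gives S for the SMILES as written).

**Retrosynthetic overview**
1. 9 ⇐ 8: removal of two MOM ethers only.
2. 8 ⇐ 7: ring B (the dihydropyranone) is closed last by forming the O1–C2 bond in an enantioselective 6-endo oxa-Michael addition of the free ortho phenol to the (E)-enone. This one C–O bond makes the ring and the only stereocentre.
3. 7 ⇐ 3 + 4: aldol condensation of the aryl methyl ketone with octadecanal (no stereochemistry at stake).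
4. 3 ⇐ 1: ring A (the benzene ring) is bought as 2,4,6-trihydroxyacetophenone, then C-methylated twice and MOM-protected on two of its three OH groups.

The catalyst of step 4 (made separately from tert-leucinol, not counted as a route step) is defined as the enantiomer that gives the 2S product; the sense of induction cannot be known beforehand, and either enantiomer can be made from the corresponding tert-leucinol.

**Step 1**
Reactants: 1 2,4,6-trihydroxyacetophenone (commercial monohydrate, dried)
Product: 2 1-(2,4,6-trihydroxy-3,5-dimethylphenyl)ethan-1-one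
Conditions: NaOMe (3 equiv), MeI (2.5 equiv), MeOH, 0 °C → reflux
Reagents that add atoms: methyl iodide, CI
Why: C-alkylation of the ambident phloroglucinol-type phenolate, whose oxygens are hydrogen-bonded by MeOH so that the two free ring carbons are methylated in turn (known C-methylation of acylphloroglucinols); no stereocentre is formed.

**Step 2**
Reactants: 2 1-(2,4,6-trihydroxy-3,5-dimethylphenyl)ethan-1-one
Product: 3 1-[2-hydroxy-4,6-bis(methoxymethoxy)-3,5-dimethylphenyl]ethan-1-one
Conditions: MOMCl (2.3 equiv), iPr2NEt (3 equiv), CH2Cl2, 0 °C → rt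
Reagents that add atoms: chloromethyl methyl ether (MOMCl), COCCl
Why: MOM protection (Williamson-type O-alkylation) takes the para OH and one of the two equivalent ortho OH groups, while the other ortho OH is locked in a hydrogen bond to the ketone and stays free as the nucleophile needed in step 4.

**Step 3**
Reactants: 3 1-[2-hydroxy-4,6-bis(methoxymethoxy)-3,5-dimethylphenyl]ethan-1-one; 4 octadecanal
Product: 7 (E)-1-[2-hydroxy-4,6-bis(methoxymethoxy)-3,5-dimethylphenyl]icos-2-en-1-one, via racemic aldol 5 (not isolated), via mesylate 6 (not isolated)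
Conditions: LiN(iPr)2 (2.2 equiv), THF, −78 °C, then 4; aq NH4Cl; crude 5: MsCl (1.2 equiv), Et3N (3 equiv), CH2Cl2, −20 → 0 °C; cold citric acid wash, chromatography
Reagents that add atoms: none
Why: Directed aldol addition of the phenoxide/enolate dianion of 3 to the aldehyde, then mesylation of the secondary alcohol and E1cB elimination (aldol condensation) to the thermodynamically favoured (E)-enone; the chelated, hindered phenol is not sulfonylated and the racemic carbinol centre of 5 is erased.

**Step 4**
Reactants: 7 (E)-1-[2-hydroxy-4,6-bis(methoxymethoxy)-3,5-dimethylphenyl]icos-2-en-1-one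
Product: 8 (2S)-2-heptadecyl-5,7-bis(methoxymethoxy)-6,8-dimethylchroman-4-one
Conditions: iminophosphorane–thiourea catalyst ArNHC(=S)NH–CH(tBu)–CH2–N=P(C6H4-4-OMe)3, Ar = 3,5-(CF3)2C6H3 (10 mol %, enantiomer giving the 2S product), toluene (0.05 M), −20 °C; AcOH quench at −20 °C, silica plug
Reagents that add atoms: none
Why: Proposed new method: the iminophosphorane (a far stronger base than the tertiary amines of cinchona catalysts) deprotonates the hydrogen-bonded phenol of 7 to a chiral aminophosphonium phenoxide ion pair, the thiourea binds the carbonyl oxygen of the enone, the phenoxide oxygen adds to one face of the β-carbon in a 6-endo-trig oxa-Michael closure that forms O1–C2, ring B and the C2 stereocentre together, and the aminophosphonium N–H protonates the enolate to release the catalyst; the closest known reaction types are the cinchona-thiourea-catalysed oxa-Michael cyclisation of alkylidene β-keto esters to chromanones and iminophosphorane-catalysed intramolecular oxa-Michael additions of alcohols to unsaturated esters, whereas an unactivated 2'-hydroxyaryl alkenyl ketone carrying a plain alkyl group has not been cyclised this way.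

**Step 5**
Reactants: 8 (2S)-2-heptadecyl-5,7-bis(methoxymethoxy)-6,8-dimethylchroman-4-one
Product: 9 (2S)-2-heptadecyl-5,7-dihydroxy-6,8-dimethylchroman-4-one
Conditions: HCl (1.25 M in MeOH), THF, 40 °C; recrystallisation (hexane/EtOAc) to upgrade ee
Reagents that add atoms: none
Why: Acid-catalysed acetal exchange (MOM ether cleavage) is too mild to open the pyranone ring, so the C2 stereocentre from step 4 is kept, and the freed 5-OH then holds the ring-closed form by hydrogen bonding to the ketone.

**Compound list**
1 | 2,4,6-trihydroxyacetophenone | CC(=O)c1c(O)cc(O)cc1O | starting material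
2 | 1-(2,4,6-trihydroxy-3,5-dimethylphenyl)ethan-1-one | CC(=O)c1c(O)c(C)c(O)c(C)c1O | intermediate
3 | 1-[2-hydroxy-4,6-bis(methoxymethoxy)-3,5-dimethylphenyl]ethan-1-one | CC(=O)c1c(O)c(C)c(OCOC)c(C)c1OCOC | intermediate
4 | octadecanal | CCCCCCCCCCCCCCCCCC=O | starting material
5 | rac-3-hydroxy-1-[2-hydroxy-4,6-bis(methoxymethoxy)-3,5-dimethylphenyl]icosan-1-one (racemic aldol, not isolated) | CCCCCCCCCCCCCCCCCC(O)CC(=O)c1c(O)c(C)c(OCOC)c(C)c1OCOC | intermediate
6 | rac-1-[2-hydroxy-4,6-bis(methoxymethoxy)-3,5-dimethylphenyl]-1-oxoicosan-3-yl methanesulfonate (not isolated) | CCCCCCCCCCCCCCCCCC(OS(C)(=O)=O)CC(=O)c1c(O)c(C)c(OCOC)c(C)c1OCOC | intermediate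
7 | (E)-1-[2-hydroxy-4,6-bis(methoxymethoxy)-3,5-dimethylphenyl]icos-2-en-1-one | CCCCCCCCCCCCCCCCC/C=C/C(=O)c1c(O)c(C)c(OCOC)c(C)c1OCOC | intermediate
8 | (2S)-2-heptadecyl-5,7-bis(methoxymethoxy)-6,8-dimethylchroman-4-one | CCCCCCCCCCCCCCCCC[C@H]1CC(=O)c2c(OCOC)c(C)c(OCOC)c(C)c2O1 | intermediate
9 | (2S)-2-heptadecyl-5,7-dihydroxy-6,8-dimethylchroman-4-one | CCCCCCCCCCCCCCCCC[C@H]1CC(=O)c2c(O)c(C)c(O)c(C)c2O1 | target

**Total step count:** 5. **Longest linear sequence:** 5 steps (1 → 2 → 3 → 7 → 8 → 9; 4 is bought).

**Three steps most likely to fail**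

Step 4 (new method). The risks are low enantioselectivity, slow turnover of the hindered hydrogen-bonded phenol, and erosion of ee if the base reopens the ring before the quench. The fallback uses known chemistry, sets out from 3 and comes back at 9. The dianion of 3 (LiN(SiMe3)2, 3.3 equiv, THF, −78 °C) is C-acylated with Boc2O to tert-butyl 3-[2-hydroxy-4,6-bis(methoxymethoxy)-3,5-dimethylphenyl]-3-oxopropanoate F1. Knoevenagel condensation of this β-keto ester with 4 (piperidine, AcOH, toluene, 4 Å sieves) gives tert-butyl 2-[2-hydroxy-4,6-bis(methoxymethoxy)-3,5-dimethylbenzoyl]icos-2-enoate F2. The established cinchona-thiourea oxa-Michael cyclisation of such doubly activated alkylidene β-keto esters (quinine- or quinidine-derived thiourea, 10 mol %, toluene, −25 °C, the pseudoenantiomer that gives 2S) then forms tert-butyl (2S)-2-heptadecyl-5,7-bis(methoxymethoxy)-6,8-dimethyl-4-oxochromane-3-carboxylate F3. TsOH·H2O in toluene at 80 °C, then MeOH, cleaves the tert-butyl ester with decarboxylation and removes both MOM groups to give 9. Material from this route also serves as the reference for the absolute configuration and the ee assay.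

Step 3. The free phenol of 7 can close onto the new enone under Et3N to give racemic 8 (which must be removed completely by chromatography), the phenol can be mesylated, and the aldehyde can be enolised by the dianion. The fallback sets out from 3 and comes back at 7 with no free phenol present while the enone is made. The last phenol of 3 is capped (NaH, MOMCl, DMF) to give 1-[2,4,6-tris(methoxymethoxy)-3,5-dimethylphenyl]ethan-1-one F4. Its lithium enolate (LiN(iPr)2, 1.1 equiv, THF, −78 °C) adds to 4 to give rac-3-hydroxy-1-[2,4,6-tris(methoxymethoxy)-3,5-dimethylphenyl]icosan-1-one F5. Mesylation (MsCl, Et3N) gives rac-1-oxo-1-[2,4,6-tris(methoxymethoxy)-3,5-dimethylphenyl]icosan-3-yl methanesulfonate F6, and DBU eliminates it to (E)-1-[2,4,6-tris(methoxymethoxy)-3,5-dimethylphenyl]icos-2-en-1-one F7. One of the two equivalent ortho MOM groups, activated by the neighbouring carbonyl, is then removed selectively (dilute HCl in MeOH/THF, 0 °C, stopped at mono-deprotection) to give 7.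

Step 1. Over-methylation to gem-dimethyl dienones and O-methylation keep the yield modest (about 40–50% expected) and the purification tedious. The fallback sets out from 1 and comes back at 2 by a reductive route that cannot over-alkylate. Double Mannich aminomethylation of the two free ring positions (aqueous CH2O, Me2NH, EtOH, rt) gives 1-{3,5-bis[(dimethylamino)methyl]-2,4,6-trihydroxyphenyl}ethan-1-one F8. Hydrogenolysis of its two benzylic C–N bonds (H2, 3 bar, Pd/C, MeOH/AcOH, 40 °C) gives 2.

**Further compounds**
F1 | step 4 | tert-butyl 3-[2-hydroxy-4,6-bis(methoxymethoxy)-3,5-dimethylphenyl]-3-oxopropanoate | CC(C)(C)OC(=O)CC(=O)c1c(O)c(C)c(OCOC)c(C)c1OCOC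
F2 | step 4 | tert-butyl 2-[2-hydroxy-4,6-bis(methoxymethoxy)-3,5-dimethylbenzoyl]icos-2-enoate (E/Z mixture) | CCCCCCCCCCCCCCCCCC=C(C(=O)OC(C)(C)C)C(=O)c1c(O)c(C)c(OCOC)c(C)c1OCOC
F3 | step 4 | tert-butyl (2S)-2-heptadecyl-5,7-bis(methoxymethoxy)-6,8-dimethyl-4-oxochromane-3-carboxylate (C3 epimers) | CCCCCCCCCCCCCCCCC[C@H]1C(C(=O)OC(C)(C)C)C(=O)c2c(OCOC)c(C)c(OCOC)c(C)c2O1
F4 | step 3 | 1-[2,4,6-tris(methoxymethoxy)-3,5-dimethylphenyl]ethan-1-one | CC(=O)c1c(OCOC)c(C)c(OCOC)c(C)c1OCOC
F5 | step 3 | rac-3-hydroxy-1-[2,4,6-tris(methoxymethoxy)-3,5-dimethylphenyl]icosan-1-one | CCCCCCCCCCCCCCCCCC(O)CC(=O)c1c(OCOC)c(C)c(OCOC)c(C)c1OCOC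
F6 | step 3 | rac-1-oxo-1-[2,4,6-tris(methoxymethoxy)-3,5-dimethylphenyl]icosan-3-yl methanesulfonate | CCCCCCCCCCCCCCCCCC(OS(C)(=O)=O)CC(=O)c1c(OCOC)c(C)c(OCOC)c(C)c1OCOC
F7 | step 3 | (E)-1-[2,4,6-tris(methoxymethoxy)-3,5-dimethylphenyl]icos-2-en-1-one | CCCCCCCCCCCCCCCCC/C=C/C(=O)c1c(OCOC)c(C)c(OCOC)c(C)c1OCOC
F8 | step 1 | 1-{3,5-bis[(dimethylamino)methyl]-2,4,6-trihydroxyphenyl}ethan-1-one | CC(=O)c1c(O)c(CN(C)C)c(O)c(CN(C)C)c1O
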